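The readings come from a simulation with made-up constants; scatter was added.

The dusk run ends with reagent left over: of 2.00 equivalents charged, the readings at 60.0 s place 1.84 in mono adduct and double product, so about 0.160 stays spare. In the dawn run the reagent is the limiting reagent, and its mono adduct readings average 48.0% at a ratio of 0.480.

| setting | dawn | dusk | blue | ochre | green |
|---|---|---|---|---|---|
| starting material | 5 mM | 5 mM | 5.0 mM | 5.0 mM | 5.0 mM |
| reagent | 2.4 mM | 10 mM | 4.00 mM | 5.00 mM | 15.0 mM |
| remark | run made earlier | run made earlier |  |  |  |
| time |  |  | 3.0 min | 3.0 min | 3.0 min |

| run | time / s | mono adduct / % | double product / % | starting material / % |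
|---|---|---|---|---|
| dawn | 20.0 | 44 | 0 | 56 |
| dawn | 40.0 | 50 | 5 | 49 |
| dawn | 50.0 | 46 | 7 | 49 |
| dawn | 80.0 | 52 | 3 | 54 |
| dawn | 90.0 | 48 | 0 | 51 |
| dusk | 10.0 | 25 | 75 | 13 |
| dusk | 25.0 | 16 | 81 | 0 |
| dusk | 40.0 | 14 | 85 | 4 |
| dusk | 60.0 | 14 | 85 | 0 |
| dusk | 90.0 | 12 | 83 | 0 |

(readings scatter by 2 percentage points)

- a reading or a percentage of double product counts all its forms, free or not

- how much mono adduct is there at the end, in percent of the starting material charged: for each flask in turn (blue, ochre, green)

The first setting is the reagent charge. Blue has a charge ratio, reagent charged per starting material charged, of 0.800. By hand, a ratio under one turns into the same fraction of mono adduct, as in the dawn run, so this reckoning gives 80.0% for blue. Ochre has a ratio of 1.00, which by hand gives 100%; if the reagent is taken up in full, that figure drops by two shares of the charge for each share of double product: one is the double product itself and one is the starting material its second reagent leaves unserved. Green has a ratio of 3.00, higher than the dusk ratio, so by hand its mono adduct falls under the dusk reading of 12%.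

The second setting is time. The flasks run 9.00 times as long as the first dawn reading, which already shows 44% mono adduct, so blue is reckoned as finished.

The forecast gives 78%, 92% and 3% for blue, ochre and green, and holds that “the first step clearly outruns the second while starting material remains”. Its blue value lies just under the ratio reckoning.

The flasks give 79.9%, 88.1% and 2.20%, within the tolerance of the forecast. Blue keeps 20.0% starting material at 3.00 min, with reagent down to 0.0342% of its own charge.

    crystals ⇌ double product, rate k1*(cs1 - [double product]) while solid is left; crystals form when [double product] > cs1 (solubility = 0.0810 mM, k = 37.7 /s)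
    reagent + mono adduct ⇌ double product (K = 144 /M, k = 68.3 /M/s)
    starting material + reagent → mono adduct (k = 65.8 /M/s)

Blue's mono adduct stands at its ratio of 0.800. Ochre's mono adduct is 88.1% at 3.00 min, less than its ratio of 1.00, and 99.6% at 30.0 min.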